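The route rests on building ring B of the flavanone half instead of joining two arenes. Ring B is a 1,2,3,4-tetrasubstituted benzene: C1' carries C2, C2' carries C8 of the luteolin unit, C3' and C4' carry adjacent oxygens. A (Z)-1-(luteolin-8-yl)buta-1,3-diene that already holds both oxygens (enol acetate beside the aryl terminus, silyl enol ether beside the CH2 terminus) adds methyl propiolate; one operation forms C1'–C2' and C5'–C6', closes ring B and, with DDQ, aromatises it. The crowded C2'–C8 biaryl bond is thus inherited from an easy Heck bond; the ester carbon becomes C2, set (S) later by a catalytic oxa-Michael closure.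

Key step: step 7

Remarks on the chemistry (assumptions and abbreviations):
- Ar = 5,7-bis(benzyloxy)-2-[3,4-bis(benzyloxy)phenyl]-4-oxo-4H-chromen-8-yl (the tetra-O-benzylluteolin-8-yl group).
- The target SMILES fixes only C2 (S). The C2'–C8 axis has four ortho substituents and is left open, so either axial form is taken as acceptable. Compounds 12–21 are handled as axial racemates, 22–24 as the two axial forms of the (2S) series, separated at the end only if they do not interconvert.
- Diene design: the oxygen at C3 is a tert-butyldimethylsilyl enol ether, which should survive isolation, heating and DDQ. The oxygen at C2 is an enol acetate, slimmer and a weaker donor than a second silyl ether, so the diene is polarised by one oxygen only and its geometry can be checked before the key step.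
- Catalyst C (step 15) is the 9-amino(9-deoxy)epi-quinine-derived N-[3,5-bis(trifluoromethyl)phenyl]thiourea or its quinidine-derived pseudoenantiomer. The two give opposite senses of induction; which one leads to (2S) is to be fixed in a pilot run on 21 (chiral HPLC and CD of the product).

Step 1
Reactants: 1 luteolin
Product: 2 5,7,3',4'-tetra-O-benzylluteolin (Ar–H)
Conditions: BnBr (6 equiv), K2CO3 (8 equiv), Bu4NI (cat.), DMF, 80 °C
Reagents that add atoms: benzyl bromide, BrCc1ccccc1
Why: Williamson etherification of all four phenols, in which excess reagent, iodide catalysis and heat are needed only for the hydrogen-bonded 5-OH.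

Step 2
Reactants: 2 5,7,3',4'-tetra-O-benzylluteolin
Product: 3 8-iodo-5,7,3',4'-tetra-O-benzylluteolin (Ar–I)
Conditions: NIS (1.1 equiv), CF3CO2H (0.3 equiv), CH2Cl2–MeCN, 0 °C → rt, dark
Reagents that add atoms: N-iodosuccinimide, O=C1CCC(=O)N1I
Why: Electrophilic aromatic iodination should take place on the phloroglucinol-type ring A and, with O5 alkylated, at C8 (between O7 and the ring oxygen), the usual site for 5,7-dialkoxyflavones, while the catechol ring is deactivated by conjugation to the pyrone.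

Step 3
Reactants: 3 8-iodo-5,7,3',4'-tetra-O-benzylluteolin; 4 methyl vinyl ketone
Product: 5 (E)-4-Ar-but-3-en-2-one
Conditions: Pd(OAc)2 (5 mol%), Bu4NCl (1 equiv), NaHCO3 (2.5 equiv), 4 (3 equiv), DMF, 70 °C
Reagents that add atoms: none
Why: Mizoroki–Heck coupling under ligand-free phase-transfer conditions, in which insertion at the unsubstituted enone terminus and syn β-hydride elimination should give the (E)-enone, the new aryl–vinyl bond being far less hindered than an aryl–aryl bond.

Step 4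
Reactants: 5 (E)-4-Ar-but-3-en-2-one
Product: 6 rac-(3S,4R)-3,4-dihydroxy-4-Ar-butan-2-one (syn diol)
Conditions: K2OsO4·2H2O (2 mol%), NMO (1.5 equiv), citric acid (1 equiv), t-BuOH–THF–H2O, rt
Reagents that add atoms: N-methylmorpholine N-oxide, C[N+]1([O-])CCOCC1; water, O
Why: Catalytic osmium tetroxide dihydroxylation with an acidic additive suited to electron-poor alkenes adds both hydroxyls to one face (syn diol, racemic, both centres erased in step 5), while the fully conjugated trisubstituted C2=C3 bond of the flavone should not be osmylated.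

Step 5
Reactants: 6 rac-(3S,4R)-3,4-dihydroxy-4-Ar-butan-2-one
Product: 8 (Z)-3-oxo-1-Ar-but-1-en-2-yl acetate, via syn-diacetate 7 (not isolated)
Conditions: Ac2O (3 equiv), Et3N (5 equiv), DMAP (cat.), CH2Cl2, 0 °C → rt; then DBU (1.2 equiv), rt
Reagents that add atoms: acetic anhydride, CC(=O)OC(C)=O
Why: Acetylation followed by E1cB β-elimination of the benzylic acetate from the enolate of the α-acetoxy ketone, the known way from acylated α,β-dihydroxy ketones to 2-acyloxy enones, should give the (Z) isomer, in which the bulky aryl group is trans to the acetyl group.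

Step 6
Reactants: 8 (Z)-3-oxo-1-Ar-but-1-en-2-yl acetate
Product: 9 (Z)-3-(tert-butyldimethylsilyloxy)-1-Ar-buta-1,3-dien-2-yl acetate
Conditions: t-BuMe2SiOTf (1.3 equiv), Et3N (3 equiv), CH2Cl2, −20 → 0 °C; NaHCO3 work-up, Et3N-deactivated silica
Reagents that add atoms: tert-butyldimethylsilyl trifluoromethanesulfonate, CC(C)(C)[Si](C)(C)OS(=O)(=O)C(F)(F)F
Why: Soft enolisation with silyl triflate and amine acts on the methyl group, the only ketone α-position that bears hydrogen, and should give the 2-silyloxy diene without touching the enol acetate geometry; any O-silylation of the flavone carbonyl is reversed on the bicarbonate work-up.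

Step 7
Reactants: 9 (Z)-3-(tert-butyldimethylsilyloxy)-1-Ar-buta-1,3-dien-2-yl acetate; 10 methyl propiolate
Product: 12 methyl 3-acetoxy-4-(tert-butyldimethylsilyloxy)-2-Ar-benzoate, via cyclohexa-1,4-diene adduct 11 (not isolated)
Conditions: 10 (8 equiv), BHT (cat.), toluene, 120 °C, sealed tube, N2; then DDQ (1.2 equiv), rt
Reagents that add atoms: none
Why: A thermal, concerted but asynchronous [4+2] cycloaddition: the silyl enol ether terminus C4 of s-cis 9 (largest HOMO coefficient, unhindered CH2) bonds first to the β-carbon of the propiolate (largest LUMO coefficient), the aryl-bearing C1 then closes onto the ester-bearing carbon, and DDQ removes a hydride and a proton from the two sp3 ring carbons of 11 to give the benzene. The closest known reaction type is the Diels–Alder addition of 2-silyloxy- and 2,3-dioxygenated buta-1,3-dienes to alkynoates followed by dehydrogenation to phenol or catechol derivatives. Ring B is closed in the intermolecular [4+2] mode, both C1'–C2' and C5'–C6' being formed in the cycloaddition. No stereocentre survives, since the only stereogenic sp3 carbon of 11 (the later C2') is flattened on aromatisation. The selectivity needed is regiochemical (ester next to the aryl-bearing carbon and para to the silyloxy carbon): the strong donor at C3 outweighs the weakly donating enol acetate at C2, the aryl group at C1 acts in the same sense, and the early bond forms at the open CH2 end, so the crowded bond at C1 is the late one. The (Z) geometry keeps the luteolinyl group on the outside of the s-cis diene, and the slim acetate keeps that terminus as open as it can be.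

Step 8
Reactants: 12 methyl 3-acetoxy-4-(tert-butyldimethylsilyloxy)-2-Ar-benzoate
Product: 13 methyl 3,4-bis(benzyloxy)-2-Ar-benzoate
Conditions: BnBr (4 equiv), K2CO3 (6 equiv), MeOH–DMF (1:4), rt → 45 °C, argon
Reagents that add atoms: benzyl bromide, BrCc1ccccc1
Why: Carbonate-mediated methanolysis of the aryl acetate and the aryl silyl ether is coupled with Williamson benzylation of each phenoxide as it forms, so the air-sensitive catechol should never accumulate and the methyl ester only exchanges with methanol.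

Step 9
Reactants: 13 methyl 3,4-bis(benzyloxy)-2-Ar-benzoate
Product: 14 3,4-bis(benzyloxy)-2-Ar-benzoic acid
Conditions: LiOH·H2O (5 equiv), THF–MeOH–H2O, 50 °C; then 1 M HCl to pH 3
Reagents that add atoms: lithium hydroxide, [Li+].[OH-]
Why: Saponification by acyl–oxygen cleavage, under which benzyl ethers are inert and the pyrone ring of the flavone should tolerate dilute hydroxide at this temperature.

Step 10
Reactants: 14 3,4-bis(benzyloxy)-2-Ar-benzoic acid
Product: 16 [3,4-bis(benzyloxy)-2-Ar-phenyl]methanol, via acyl imidazolide 15 (not isolated)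
Conditions: CDI (1.3 equiv), THF, rt → 40 °C; then NaBH4 (3 equiv), H2O, 0 °C
Reagents that add atoms: none
Why: Borohydride reduction of the acyl imidazolide gives the primary alcohol, and NaBH4 at 0 °C should leave the 2-aryl-γ-pyrone carbonyl of the flavone untouched, which is the reason the ester is not reduced directly with an aluminium hydride.

Step 11
Reactants: 16 [3,4-bis(benzyloxy)-2-Ar-phenyl]methanol
Product: 17 3,4-bis(benzyloxy)-2-Ar-benzaldehyde
Conditions: Dess–Martin periodinane (1.3 equiv), CH2Cl2, 0 °C → rt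
Reagents that add atoms: none
Why: Dess–Martin oxidation of the benzylic alcohol should stop cleanly at the aldehyde under neutral conditions that spare the benzyl ethers and the flavone.

Step 12
Reactants: 18 2',4',6'-trihydroxyacetophenone
Product: 19 1-[2,4-bis(benzyloxy)-6-hydroxyphenyl]ethanone
Conditions: BnBr (2.1 equiv), K2CO3 (2.2 equiv), DMF, rt
Reagents that add atoms: benzyl bromide, BrCc1ccccc1
Why: Williamson etherification of the para hydroxyl and one of the two equivalent ortho hydroxyls, the remaining ortho hydroxyl being deactivated by its hydrogen bond to the acetyl group.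

Step 13
Reactants: 19 1-[2,4-bis(benzyloxy)-6-hydroxyphenyl]ethanone
Product: 20 tert-butyl 3-[2,4-bis(benzyloxy)-6-hydroxyphenyl]-3-oxopropanoate
Conditions: LiN(SiMe3)2 (3.3 equiv), THF, −78 °C; Boc2O (1.2 equiv), −78 → 0 °C; aq NH4Cl
Reagents that add atoms: di-tert-butyl dicarbonate, CC(C)(C)OC(=O)OC(=O)OC(C)(C)C
Why: Claisen-type C-acylation of the lithium enolate of the phenoxide–enolate dianion, in which the more acidic β-ketoester takes up the third equivalent of base and the tert-butyl ester resists lactonisation to a 4-hydroxycoumarin.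

Step 14
Reactants: 17 3,4-bis(benzyloxy)-2-Ar-benzaldehyde; 20 tert-butyl 3-[2,4-bis(benzyloxy)-6-hydroxyphenyl]-3-oxopropanoate
Product: 21 tert-butyl 2-[2,4-bis(benzyloxy)-6-hydroxybenzoyl]-3-[3,4-bis(benzyloxy)-2-Ar-phenyl]prop-2-enoate (E/Z mixture)
Conditions: piperidine (0.2 equiv), AcOH (0.2 equiv), 4 Å molecular sieves, toluene, rt → 40 °C
Reagents that add atoms: none
Why: Knoevenagel condensation under piperidinium acetate catalysis, in which the hydrogen-bonded phenol is a poor nucleophile at near-neutral pH, so uncatalysed (racemic) ring closure should stay slow.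

Step 15
Reactants: 21 tert-butyl 2-[2,4-bis(benzyloxy)-6-hydroxybenzoyl]-3-[3,4-bis(benzyloxy)-2-Ar-phenyl]prop-2-enoate
Product: 23 (2S)-5,7-bis(benzyloxy)-2-[3,4-bis(benzyloxy)-2-Ar-phenyl]chroman-4-one, via flavanone-3-carboxylate 22 (not isolated)
Conditions: catalyst C (10 mol%), toluene, −25 °C; then TsOH·H2O (0.5 equiv), 80 °C
Reagents that add atoms: none
Why: Enantioselective 6-endo-trig oxa-Michael addition to an alkylidene β-ketoester under bifunctional thiourea–amine catalysis, the established activation mode for this substrate class: the thiourea holds the β-ketoester while the quinuclidine delivers the phenol to one alkene face and so sets C2 under catalyst control, after which acid cleaves the tert-butyl ester and decarboxylation erases C3 without touching C2.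

Step 16
Reactants: 23 (2S)-5,7-bis(benzyloxy)-2-[3,4-bis(benzyloxy)-2-Ar-phenyl]chroman-4-one
Product: 24 (2S)-2-[2-(5,7-dihydroxy-2-(3,4-dihydroxyphenyl)-4-oxo-4H-chromen-8-yl)-3,4-dihydroxyphenyl]-5,7-dihydroxychroman-4-one (CNP0265600.1)
Conditions: H2 (1 atm), 10% Pd/C, THF–MeOH (1:1), rt
Reagents that add atoms: none
Why: Catalytic hydrogenolysis of all eight benzyl ethers is neutral and so cannot open the flavanone ring and epimerise C2, while the flavone C2=C3 bond and the benzylic C2–O bond of the flavanone are reduced far more slowly, so the reaction is to be stopped at the calculated hydrogen uptake.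

Compound list
1 | luteolin | O=c1cc(-c2ccc(O)c(O)c2)oc2cc(O)cc(O)c12 | starting material
2 | 5,7,3',4'-tetra-O-benzylluteolin (Ar–H) | O=c1cc(-c2ccc(OCc3ccccc3)c(OCc3ccccc3)c2)oc2cc(OCc3ccccc3)cc(OCc3ccccc3)c12 | intermediate
3 | 8-iodo-5,7,3',4'-tetra-O-benzylluteolin (Ar–I) | Ic1c(OCc2ccccc2)cc(OCc2ccccc2)c2c(=O)cc(-c3ccc(OCc4ccccc4)c(OCc4ccccc4)c3)oc12 | intermediate
4 | methyl vinyl ketone | C=CC(C)=O | starting material
5 | (E)-4-Ar-but-3-en-2-one | CC(=O)/C=C/c1c(OCc2ccccc2)cc(OCc2ccccc2)c2c(=O)cc(-c3ccc(OCc4ccccc4)c(OCc4ccccc4)c3)oc12 | intermediate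
6 | rac-(3S,4R)-3,4-dihydroxy-4-Ar-butan-2-one (syn diol, racemate; one enantiomer drawn) | CC(=O)[C@@H](O)[C@H](O)c1c(OCc2ccccc2)cc(OCc2ccccc2)c2c(=O)cc(-c3ccc(OCc4ccccc4)c(OCc4ccccc4)c3)oc12 | intermediate
7 | rac-syn-3,4-diacetoxy-4-Ar-butan-2-one (racemate; one enantiomer drawn; not isolated) | CC(=O)[C@@H](OC(C)=O)[C@H](OC(C)=O)c1c(OCc2ccccc2)cc(OCc2ccccc2)c2c(=O)cc(-c3ccc(OCc4ccccc4)c(OCc4ccccc4)c3)oc12 | intermediate
8 | (Z)-3-oxo-1-Ar-but-1-en-2-yl acetate | CC(=O)/C(OC(C)=O)=C/c1c(OCc2ccccc2)cc(OCc2ccccc2)c2c(=O)cc(-c3ccc(OCc4ccccc4)c(OCc4ccccc4)c3)oc12 | intermediate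
9 | (Z)-3-(tert-butyldimethylsilyloxy)-1-Ar-buta-1,3-dien-2-yl acetate | C=C(O[Si](C)(C)C(C)(C)C)/C(OC(C)=O)=C/c1c(OCc2ccccc2)cc(OCc2ccccc2)c2c(=O)cc(-c3ccc(OCc4ccccc4)c(OCc4ccccc4)c3)oc12 | intermediate
10 | methyl propiolate | C#CC(=O)OC | starting material
11 | methyl 5-acetoxy-4-(tert-butyldimethylsilyloxy)-6-Ar-cyclohexa-1,4-diene-1-carboxylate (racemic; not isolated) | COC(=O)C5=CCC(O[Si](C)(C)C(C)(C)C)=C(OC(C)=O)C5c1c(OCc2ccccc2)cc(OCc2ccccc2)c2c(=O)cc(-c3ccc(OCc4ccccc4)c(OCc4ccccc4)c3)oc12 | intermediate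
12 | methyl 3-acetoxy-4-(tert-butyldimethylsilyloxy)-2-Ar-benzoate | COC(=O)c5ccc(O[Si](C)(C)C(C)(C)C)c(OC(C)=O)c5-c1c(OCc2ccccc2)cc(OCc2ccccc2)c2c(=O)cc(-c3ccc(OCc4ccccc4)c(OCc4ccccc4)c3)oc12 | intermediate
13 | methyl 3,4-bis(benzyloxy)-2-Ar-benzoate | COC(=O)c5ccc(OCc6ccccc6)c(OCc6ccccc6)c5-c1c(OCc2ccccc2)cc(OCc2ccccc2)c2c(=O)cc(-c3ccc(OCc4ccccc4)c(OCc4ccccc4)c3)oc12 | intermediate
14 | 3,4-bis(benzyloxy)-2-Ar-benzoic acid | OC(=O)c5ccc(OCc6ccccc6)c(OCc6ccccc6)c5-c1c(OCc2ccccc2)cc(OCc2ccccc2)c2c(=O)cc(-c3ccc(OCc4ccccc4)c(OCc4ccccc4)c3)oc12 | intermediate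
15 | 1-[3,4-bis(benzyloxy)-2-Ar-benzoyl]imidazole (not isolated) | O=C(n5ccnc5)c6ccc(OCc7ccccc7)c(OCc7ccccc7)c6-c1c(OCc2ccccc2)cc(OCc2ccccc2)c2c(=O)cc(-c3ccc(OCc4ccccc4)c(OCc4ccccc4)c3)oc12 | intermediate
16 | [3,4-bis(benzyloxy)-2-Ar-phenyl]methanol | OCc5ccc(OCc6ccccc6)c(OCc6ccccc6)c5-c1c(OCc2ccccc2)cc(OCc2ccccc2)c2c(=O)cc(-c3ccc(OCc4ccccc4)c(OCc4ccccc4)c3)oc12 | intermediate
17 | 3,4-bis(benzyloxy)-2-Ar-benzaldehyde | O=Cc5ccc(OCc6ccccc6)c(OCc6ccccc6)c5-c1c(OCc2ccccc2)cc(OCc2ccccc2)c2c(=O)cc(-c3ccc(OCc4ccccc4)c(OCc4ccccc4)c3)oc12 | intermediate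
18 | 2',4',6'-trihydroxyacetophenone | CC(=O)c1c(O)cc(O)cc1O | starting material
19 | 1-[2,4-bis(benzyloxy)-6-hydroxyphenyl]ethanone | CC(=O)c1c(O)cc(OCc2ccccc2)cc1OCc1ccccc1 | intermediate
20 | tert-butyl 3-[2,4-bis(benzyloxy)-6-hydroxyphenyl]-3-oxopropanoate | CC(C)(C)OC(=O)CC(=O)c1c(O)cc(OCc2ccccc2)cc1OCc1ccccc1 | intermediate
21 | tert-butyl 2-[2,4-bis(benzyloxy)-6-hydroxybenzoyl]-3-[3,4-bis(benzyloxy)-2-Ar-phenyl]prop-2-enoate (E/Z mixture) | CC(C)(C)OC(=O)C(=Cc5ccc(OCc6ccccc6)c(OCc6ccccc6)c5-c1c(OCc2ccccc2)cc(OCc2ccccc2)c2c(=O)cc(-c3ccc(OCc4ccccc4)c(OCc4ccccc4)c3)oc12)C(=O)c7c(O)cc(OCc8ccccc8)cc7OCc7ccccc7 | intermediate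
22 | tert-butyl (2S)-5,7-bis(benzyloxy)-2-[3,4-bis(benzyloxy)-2-Ar-phenyl]-4-oxochromane-3-carboxylate (C3 epimers and enol; not isolated) | O=C9C(C(=O)OC(C)(C)C)[C@@H](c5ccc(OCc6ccccc6)c(OCc6ccccc6)c5-c1c(OCc2ccccc2)cc(OCc2ccccc2)c2c(=O)cc(-c3ccc(OCc4ccccc4)c(OCc4ccccc4)c3)oc12)Oc7cc(OCc8ccccc8)cc(OCc8ccccc8)c79 | intermediate
23 | (2S)-5,7-bis(benzyloxy)-2-[3,4-bis(benzyloxy)-2-Ar-phenyl]chroman-4-one | O=C9C[C@@H](c5ccc(OCc6ccccc6)c(OCc6ccccc6)c5-c1c(OCc2ccccc2)cc(OCc2ccccc2)c2c(=O)cc(-c3ccc(OCc4ccccc4)c(OCc4ccccc4)c3)oc12)Oc7cc(OCc8ccccc8)cc(OCc8ccccc8)c79 | intermediate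
24 | (2S)-2-[2-(5,7-dihydroxy-2-(3,4-dihydroxyphenyl)-4-oxo-4H-chromen-8-yl)-3,4-dihydroxyphenyl]-5,7-dihydroxychroman-4-one (CNP0265600.1) | O=C1C[C@@H](c2ccc(O)c(O)c2-c2c(O)cc(O)c3c(=O)cc(-c4ccc(O)c(O)c4)oc23)Oc2cc(O)cc(O)c21 | target

Total step count: 16. Longest linear sequence: 14 steps (steps 1–11 and 14–16, from luteolin); steps 12 and 13 make the second fragment.

Steps most likely to fail

Step 7. The cycloaddition may be too slow at the crowded aryl-bearing diene terminus, so that loss of the silyl enol ether or oligomerisation of the alkyne wins, or bond formation may occur in the reverse orientation. The fallback makes the biaryl bond by Suzuki–Miyaura coupling. It sets out from 3, which Miyaura borylation (B2pin2, PdCl2(dppf), KOAc, dioxane, 90 °C) should convert into 8-(4,4,5,5-tetramethyl-1,3,2-dioxaborolan-2-yl)-5,7,3',4'-tetra-O-benzylluteolin F1. The partner starts from purchased 2-bromo-3-hydroxy-4-methoxybenzaldehyde F2, which is demethylated (BBr3, CH2Cl2, −78 → 0 °C) to 2-bromo-3,4-dihydroxybenzaldehyde F3 and benzylated (BnBr, K2CO3, DMF) to 2-bromo-3,4-bis(benzyloxy)benzaldehyde F4. Coupling of F1 with F4 (Pd(OAc)2, SPhos, K3PO4, toluene–H2O, 100 °C) should give aldehyde 17, where the route is rejoined.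

Step 15. Facial selectivity may be poor because the stereogenic axis next to the reacting carbon competes with the catalyst (a mismatched pairing for one axial form), and uncatalysed closure may erode the enantiomeric purity. The fallback is racemic closure followed by resolution. It sets out from 17 and 19: Claisen–Schmidt condensation (KOH, EtOH–THF, rt) should give (E)-1-[2,4-bis(benzyloxy)-6-hydroxyphenyl]-3-[3,4-bis(benzyloxy)-2-Ar-phenyl]prop-2-en-1-one F5. Base-mediated ring closure (NaOAc, EtOH, reflux) should give racemic 5,7-bis(benzyloxy)-2-[3,4-bis(benzyloxy)-2-Ar-phenyl]chroman-4-one F6. Preparative HPLC on an amylose tris(3,5-dimethylphenylcarbamate) phase delivers the (2S) series, which is 23, where the route is rejoined; the (2R) material can be re-equilibrated through the chalcone and recycled.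

Step 2. Iodination may leak to C6 or to the catechol ring of the luteolin unit. The fallback builds the iodoflavone from a pre-iodinated ring A. It sets out from 19, where iodination ortho to the chelated phenol (BnNMe3·ICl2, CaCO3, CH2Cl2–MeOH, rt) should give 1-[4,6-bis(benzyloxy)-2-hydroxy-3-iodophenyl]ethanone F7. Claisen–Schmidt condensation with purchased 3,4-bis(benzyloxy)benzaldehyde F8 (KOH, EtOH, rt) should give (E)-1-[4,6-bis(benzyloxy)-2-hydroxy-3-iodophenyl]-3-[3,4-bis(benzyloxy)phenyl]prop-2-en-1-one F9. Oxidative cyclisation (I2 cat., DMSO, 120 °C) then gives 3, where the route is rejoined.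

Further compounds
F1 | step 7 | 8-(4,4,5,5-tetramethyl-1,3,2-dioxaborolan-2-yl)-5,7,3',4'-tetra-O-benzylluteolin | CC5(C)OB(OC5(C)C)c1c(OCc2ccccc2)cc(OCc2ccccc2)c2c(=O)cc(-c3ccc(OCc4ccccc4)c(OCc4ccccc4)c3)oc12
F2 | step 7 | 2-bromo-3-hydroxy-4-methoxybenzaldehyde (purchased) | O=Cc1ccc(OC)c(O)c1Br
F3 | step 7 | 2-bromo-3,4-dihydroxybenzaldehyde | O=Cc1ccc(O)c(O)c1Br
F4 | step 7 | 2-bromo-3,4-bis(benzyloxy)benzaldehyde | O=Cc1ccc(OCc2ccccc2)c(OCc2ccccc2)c1Br
F5 | step 15 | (E)-1-[2,4-bis(benzyloxy)-6-hydroxyphenyl]-3-[3,4-bis(benzyloxy)-2-Ar-phenyl]prop-2-en-1-one | O=C(/C=C/c5ccc(OCc6ccccc6)c(OCc6ccccc6)c5-c1c(OCc2ccccc2)cc(OCc2ccccc2)c2c(=O)cc(-c3ccc(OCc4ccccc4)c(OCc4ccccc4)c3)oc12)c7c(O)cc(OCc8ccccc8)cc7OCc7ccccc7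
F6 | step 15 | racemic 5,7-bis(benzyloxy)-2-[3,4-bis(benzyloxy)-2-Ar-phenyl]chroman-4-one | O=C9CC(c5ccc(OCc6ccccc6)c(OCc6ccccc6)c5-c1c(OCc2ccccc2)cc(OCc2ccccc2)c2c(=O)cc(-c3ccc(OCc4ccccc4)c(OCc4ccccc4)c3)oc12)Oc7cc(OCc8ccccc8)cc(OCc8ccccc8)c79
F7 | step 2 | 1-[4,6-bis(benzyloxy)-2-hydroxy-3-iodophenyl]ethanone | CC(=O)c1c(O)c(I)c(OCc2ccccc2)cc1OCc1ccccc1
F8 | step 2 | 3,4-bis(benzyloxy)benzaldehyde (purchased) | O=Cc1ccc(OCc2ccccc2)c(OCc2ccccc2)c1
F9 | step 2 | (E)-1-[4,6-bis(benzyloxy)-2-hydroxy-3-iodophenyl]-3-[3,4-bis(benzyloxy)phenyl]prop-2-en-1-one | O=C(/C=C/c1ccc(OCc2ccccc2)c(OCc2ccccc2)c1)c1c(O)c(I)c(OCc2ccccc2)cc1OCc1ccccc1
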